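Ring A is numbered C1 (butyryl-bearing), C2 (OH), C3 (H), C4 (O), C5 (CH2 to ring B), C6 (O). Everything rests on cutting the C1–acyl and C2–O bonds together: a C1≡C2 aryne, polarised by the C6 benzyloxy group, inserts into the acyl–oxygen bond of butyric acid and sets the ortho-hydroxy ketone pair in one operation. Its precursor is the ring A ortho-trimethylsilyl triflate with benzyl ethers at O4 and O6 and ring B attached as its bis methyl enol ether. Because ring B ketones cannot meet butyllithium, silicon and triflate are placed on a formyl-bearing ring A piece first, and ring B is joined afterwards by reductive alkylation.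

Key step: step 9

Remark: ring B of 13 and 16 is drawn as the cross-conjugated 3,5-dimethoxy dienone; any regioisomeric bis enol ether formed in step 8 would mask the same acidity and converge on 17 in step 10.
Remark: 1-(2,4,6-trihydroxyphenyl)propan-1-one (1) and 3,5-bis(benzyloxy)phenol (3) are taken as purchased.

Step 1
Reactants: 1 1-(2,4,6-trihydroxyphenyl)propan-1-one
Product: 2 3,5-dihydroxy-4,4-dimethyl-2-propanoylcyclohexa-2,5-dien-1-one
Conditions: NaOMe, MeI (2 equiv), MeOH, 0 °C to rt
Reagents that add atoms: iodomethane, CI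
Why: Alkylative dearomatisation of an acylphloroglucinol: the polyphenolate is methylated on carbon, and the second methyl group enters at the same ring carbon because the mono-C-methylated ring is again deprotonated to a soft carbon nucleophile, which should give the gem-dimethyl trione when two equivalents of iodomethane are used.

Step 2
Reactants: 3 3,5-bis(benzyloxy)phenol
Product: 4 2,6-bis(benzyloxy)-4-hydroxybenzaldehyde
Conditions: POCl3, DMF, 0 °C to rt; then ice-water
Reagents that add atoms: N,N-dimethylformamide, CN(C)C=O; water, O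
Why: Vilsmeier–Haack formylation, in which the chloroiminium ion should attack the carbon para to the free hydroxyl and between the two ether oxygens, as 3,5-dialkoxyphenols generally do, the less polar ortho-formyl isomer being removable by chromatography if it forms.

Step 3
Reactants: 4 2,6-bis(benzyloxy)-4-hydroxybenzaldehyde
Product: 5 2,6-bis(benzyloxy)-3-bromo-4-hydroxybenzaldehyde
Conditions: NBS (1.0 equiv), MeCN, 0 °C
Reagents that add atoms: N-bromosuccinimide, O=C1CCC(=O)N1Br
Why: Electrophilic aromatic bromination in which only the two equivalent positions ortho to the hydroxyl are open, so that one equivalent of NBS should give a single monobromide with the halogen between the hydroxyl and a benzyloxy group.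

Step 4
Reactants: 5 2,6-bis(benzyloxy)-3-bromo-4-hydroxybenzaldehyde
Product: 6 2,6-bis(benzyloxy)-3-bromo-4-(trimethylsilyloxy)benzaldehyde
Conditions: HMDS, THF, 70 °C; evaporate
Reagents that add atoms: hexamethyldisilazane, C[Si](C)(C)N[Si](C)(C)C
Why: O-Silylation of an acidic phenol with HMDS, which releases only ammonia and leaves the aldehyde untouched, so that the moisture-sensitive silyl ether can be used after evaporation.

Step 5
Reactants: 6 2,6-bis(benzyloxy)-3-bromo-4-(trimethylsilyloxy)benzaldehyde
Product: 7 2-[2,6-bis(benzyloxy)-3-bromo-4-(trimethylsilyloxy)phenyl]-1,3-dioxolane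
Conditions: TMSOCH2CH2OTMS, TMSOTf (cat.), CH2Cl2, −78 to −20 °C; pyridine quench
Reagents that add atoms: 1,2-bis(trimethylsilyloxy)ethane, C[Si](C)(C)OCCO[Si](C)(C)C
Why: Aprotic acetalisation with the bis-silylated diol and catalytic TMSOTf, which works on hindered and electron-rich aldehydes at low temperature, keeps the aryl silyl ether and hides the formyl group from butyllithium.

Step 6
Reactants: 7 2-[2,6-bis(benzyloxy)-3-bromo-4-(trimethylsilyloxy)phenyl]-1,3-dioxolane
Product: 10 3,5-bis(benzyloxy)-4-formyl-2-(trimethylsilyl)phenyl trifluoromethanesulfonate, via lithium silylphenolate 8 (not isolated), via dioxolane triflate 9 (not isolated)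
Conditions: n-BuLi (1.05 equiv), THF, −78 °C; Tf2O, −78 to 0 °C; then 1 M aq. HCl, THF, rt
Reagents that add atoms: trifluoromethanesulfonic anhydride, O=S(=O)(OS(=O)(=O)C(F)(F)F)C(F)(F)F; water, O
Why: Bromine–lithium exchange gives the aryllithium beside the silyloxy group, a 1,3 oxygen-to-carbon silyl shift (retro-Brook rearrangement) delivers the ortho-silyl phenolate faster than butyllithium can attack elsewhere, triflation in the flask gives the silyl triflate, and dilute acid then frees the aldehyde while the aryl–silicon bond, deactivated by the triflate, should hold.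

Step 7
Reactants: 10 3,5-bis(benzyloxy)-4-formyl-2-(trimethylsilyl)phenyl trifluoromethanesulfonate; 2 3,5-dihydroxy-4,4-dimethyl-2-propanoylcyclohexa-2,5-dien-1-one
Product: 12 3,5-bis(benzyloxy)-4-[(2,4-dihydroxy-3,3-dimethyl-6-oxo-5-propanoylcyclohexa-1,4-dien-1-yl)methyl]-2-(trimethylsilyl)phenyl trifluoromethanesulfonate, via Knoevenagel adduct 11 (not isolated)
Conditions: L-proline (20 mol %), Hantzsch ester (1.2 equiv), CH2Cl2, rt
Reagents that add atoms: none
Why: Organocatalytic reductive alkylation of a cyclic 1,3-dione: proline activates the aldehyde as its iminium ion, the ring B carbon between two carbonyl groups (C6 of 2) condenses with it (Knoevenagel), and the resulting electron-poor arylidene trione takes a hydride from the dihydropyridine before a second trione can add, under neutral conditions that spare silane, triflate and benzyl ethers.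

Step 8
Reactants: 12 3,5-bis(benzyloxy)-4-[(2,4-dihydroxy-3,3-dimethyl-6-oxo-5-propanoylcyclohexa-1,4-dien-1-yl)methyl]-2-(trimethylsilyl)phenyl trifluoromethanesulfonate
Product: 13 3,5-bis(benzyloxy)-4-[(2,4-dimethoxy-3,3-dimethyl-6-oxo-5-propanoylcyclohexa-1,4-dien-1-yl)methyl]-2-(trimethylsilyl)phenyl trifluoromethanesulfonate
Conditions: TMSCHN2 (excess), PhMe/MeOH, 0 °C to rt
Reagents that add atoms: (trimethylsilyl)diazomethane, C[Si](C)(C)C=[N+]=[N-]
Why: Diazoalkane O-methylation of the two strongly acidic enols of ring B, which needs no base and no fluoride and therefore spares the silyl triflate, removes every proton that could compete with butyrate in the next step.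

Step 9
Reactants: 13 3,5-bis(benzyloxy)-4-[(2,4-dimethoxy-3,3-dimethyl-6-oxo-5-propanoylcyclohexa-1,4-dien-1-yl)methyl]-2-(trimethylsilyl)phenyl trifluoromethanesulfonate; 14 butyric acid
Product: 16 1-{2,4-bis(benzyloxy)-3-[(2,4-dimethoxy-3,3-dimethyl-6-oxo-5-propanoylcyclohexa-1,4-dien-1-yl)methyl]-6-hydroxyphenyl}butan-1-one, via ring A aryne 15 (not isolated)
Conditions: butyric acid (1.5 equiv), CsF (4 equiv), THF, 125 °C, sealed tube
Reagents that add atoms: none
Why: Fluoride attacks silicon, the C1 carbanion expels the C2 triflate and the C1≡C2 aryne 15 forms. Butyrate then adds through oxygen at C2, and the C1 aryl anion attacks the ester carbonyl through a four-membered alkoxide that opens to the C1 ketone and the C2 phenoxide (an aryne insertion into the acyl–oxygen bond, ending in an anionic Fries-type 1,3-acyl shift). The closest known reaction is the CsF-mediated carbon–oxygen insertion of arynes from ortho-silylaryl triflates into carboxylic acids, which gives ortho-hydroxyaryl ketones. No ring is closed and no stereocentre is created. The step needs regioselectivity, secured by the C6 benzyloxy group, whose inductive pull distorts the aryne so that the nucleophile enters at the remote, unhindered C2 and the charge develops at C1 beside that oxygen. It also needs chemoselectivity for butyrate, secured by ring B carrying no acidic enol, while the high temperature in THF favours the intramolecular acyl shift over protonation of the aryl anion.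

Step 10
Reactants: 16 1-{2,4-bis(benzyloxy)-3-[(2,4-dimethoxy-3,3-dimethyl-6-oxo-5-propanoylcyclohexa-1,4-dien-1-yl)methyl]-6-hydroxyphenyl}butan-1-one
Product: 17 1-{2,4-bis(benzyloxy)-3-[(2,4-dihydroxy-3,3-dimethyl-6-oxo-5-propanoylcyclohexa-1,4-dien-1-yl)methyl]-6-hydroxyphenyl}butan-1-one
Conditions: 1 M aq. HCl, THF, 40 °C
Reagents that add atoms: water, O
Why: Acid-catalysed addition–elimination of water at the two vinylogous ester carbons returns the ring B trione, while the benzyl ethers at O4 and O6 keep ring A from cyclising onto ring B or losing the methylene bridge.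

Step 11
Reactants: 17 1-{2,4-bis(benzyloxy)-3-[(2,4-dihydroxy-3,3-dimethyl-6-oxo-5-propanoylcyclohexa-1,4-dien-1-yl)methyl]-6-hydroxyphenyl}butan-1-one
Product: 18 2-[(3-butanoyl-2,4,6-trihydroxyphenyl)methyl]-3,5-dihydroxy-4,4-dimethyl-6-propanoylcyclohexa-2,5-dien-1-one
Conditions: H2 (1 atm), 10% Pd/C, EtOAc, rt
Reagents that add atoms: none
Why: Hydrogenolysis of the two aryl benzyl ethers over Pd/C under neutral conditions, in which the fully enolised trione and the hydrogen-bonded aryl ketones resist reduction, should give the achiral target, which has no stereocentre to set.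

Compound list
1 | 1-(2,4,6-trihydroxyphenyl)propan-1-one | CCC(=O)c1c(O)cc(O)cc1O | starting material
2 | 3,5-dihydroxy-4,4-dimethyl-2-propanoylcyclohexa-2,5-dien-1-one (propionylfilicinic acid) | CCC(=O)C1=C(O)C(C)(C)C(O)=CC1=O | intermediate
3 | 3,5-bis(benzyloxy)phenol | Oc1cc(OCc2ccccc2)cc(OCc2ccccc2)c1 | starting material
4 | 2,6-bis(benzyloxy)-4-hydroxybenzaldehyde | O=Cc1c(OCc2ccccc2)cc(O)cc1OCc1ccccc1 | intermediate
5 | 2,6-bis(benzyloxy)-3-bromo-4-hydroxybenzaldehyde | O=Cc1c(OCc2ccccc2)c(Br)c(O)cc1OCc1ccccc1 | intermediate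
6 | 2,6-bis(benzyloxy)-3-bromo-4-(trimethylsilyloxy)benzaldehyde | O=Cc1c(OCc2ccccc2)c(Br)c(O[Si](C)(C)C)cc1OCc1ccccc1 | intermediate
7 | 2-[2,6-bis(benzyloxy)-3-bromo-4-(trimethylsilyloxy)phenyl]-1,3-dioxolane | C[Si](C)(C)Oc1cc(OCc2ccccc2)c(C2OCCO2)c(OCc2ccccc2)c1Br | intermediate
8 | lithium 3,5-bis(benzyloxy)-4-(1,3-dioxolan-2-yl)-2-(trimethylsilyl)phenolate | [Li+].[O-]c1cc(OCc2ccccc2)c(C2OCCO2)c(OCc2ccccc2)c1[Si](C)(C)C | intermediate (not isolated)
9 | 3,5-bis(benzyloxy)-4-(1,3-dioxolan-2-yl)-2-(trimethylsilyl)phenyl trifluoromethanesulfonate | C[Si](C)(C)c1c(OS(=O)(=O)C(F)(F)F)cc(OCc2ccccc2)c(C2OCCO2)c1OCc1ccccc1 | intermediate (not isolated)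
10 | 3,5-bis(benzyloxy)-4-formyl-2-(trimethylsilyl)phenyl trifluoromethanesulfonate | C[Si](C)(C)c1c(OS(=O)(=O)C(F)(F)F)cc(OCc2ccccc2)c(C=O)c1OCc1ccccc1 | intermediate
11 | 3,5-bis(benzyloxy)-4-[(4-hydroxy-3,3-dimethyl-2,6-dioxo-5-propanoylcyclohex-4-en-1-ylidene)methyl]-2-(trimethylsilyl)phenyl trifluoromethanesulfonate (alkene geometry not defined, lost on reduction) | C[Si](C)(C)c1c(OS(=O)(=O)C(F)(F)F)cc(OCc2ccccc2)c(C=C2C(=O)C(C)(C)C(O)=C(C(=O)CC)C2=O)c1OCc1ccccc1 | intermediate (not isolated)
12 | 3,5-bis(benzyloxy)-4-[(2,4-dihydroxy-3,3-dimethyl-6-oxo-5-propanoylcyclohexa-1,4-dien-1-yl)methyl]-2-(trimethylsilyl)phenyl trifluoromethanesulfonate | C[Si](C)(C)c1c(OS(=O)(=O)C(F)(F)F)cc(OCc2ccccc2)c(CC2=C(O)C(C)(C)C(O)=C(C(=O)CC)C2=O)c1OCc1ccccc1 | intermediate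
13 | 3,5-bis(benzyloxy)-4-[(2,4-dimethoxy-3,3-dimethyl-6-oxo-5-propanoylcyclohexa-1,4-dien-1-yl)methyl]-2-(trimethylsilyl)phenyl trifluoromethanesulfonate | C[Si](C)(C)c1c(OS(=O)(=O)C(F)(F)F)cc(OCc2ccccc2)c(CC2=C(OC)C(C)(C)C(OC)=C(C(=O)CC)C2=O)c1OCc1ccccc1 | intermediate (key-step precursor)
14 | butyric acid | CCCC(=O)O | starting material
15 | ring A aryne: 13 without the silyl and triflate groups, C1≡C2 triple bond | C1(OCc2ccccc2)=C(CC2=C(OC)C(C)(C)C(OC)=C(C(=O)CC)C2=O)C(OCc2ccccc2)=CC#C1 | intermediate (not isolated)
16 | 1-{2,4-bis(benzyloxy)-3-[(2,4-dimethoxy-3,3-dimethyl-6-oxo-5-propanoylcyclohexa-1,4-dien-1-yl)methyl]-6-hydroxyphenyl}butan-1-one | CCCC(=O)c1c(O)cc(OCc2ccccc2)c(CC2=C(OC)C(C)(C)C(OC)=C(C(=O)CC)C2=O)c1OCc1ccccc1 | intermediate (key-step product)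
17 | 1-{2,4-bis(benzyloxy)-3-[(2,4-dihydroxy-3,3-dimethyl-6-oxo-5-propanoylcyclohexa-1,4-dien-1-yl)methyl]-6-hydroxyphenyl}butan-1-one | CCCC(=O)c1c(O)cc(OCc2ccccc2)c(CC2=C(O)C(C)(C)C(O)=C(C(=O)CC)C2=O)c1OCc1ccccc1 | intermediate
18 | 2-[(3-butanoyl-2,4,6-trihydroxyphenyl)methyl]-3,5-dihydroxy-4,4-dimethyl-6-propanoylcyclohexa-2,5-dien-1-one (achiral) | CCCC(=O)c1c(O)cc(O)c(CC2=C(O)C(C)(C)C(O)=C(C(=O)CC)C2=O)c1O | target

Total step count: 11. Longest linear sequence: 10 steps (steps 2 to 11, from 3 to 18); step 1 is a one-step branch that joins at step 7.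

Steps most likely to fail

Step 9. Proton transfer to the C1 aryl anion (from bifluoride, from excess acid, or from the α-CH2 of the aryl butyrate just formed) may outrun the four-membered acyl shift. The reaction would then stop at O-arylation without forming the ketone. At 125 °C butyrate or fluoride may also dealkylate the ring B methyl enol ethers, freeing an enolate that competes for the aryne. The fallback abandons the aryne and uses the classical one-carbon union of two unprotected halves. It sets out from 2 and comes back at 18. Friedel–Crafts acylation of phloroglucinol with butyryl chloride (AlCl3) should give 1-(2,4,6-trihydroxyphenyl)butan-1-one F1. F1, 2 and aqueous formaldehyde are then combined in dilute aqueous NaOH at 0 °C and acidified. Formaldehyde condenses at the ring B carbon between two carbonyl groups, and the resulting methylene trione is attacked by one of the two equivalent free ring carbons of F1, which should give 18 directly. The two symmetrical methylene-bis by-products that are expected alongside would be removed by chromatography.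

Step 7. Iminium formation and condensation may be slow at the aldehyde flanked by two benzyloxy groups, or a second trione may add to 11 before hydride transfer. The fallback replaces condensation and reduction by an alkylation. It sets out from 10 and comes back at 12. NaBH4 (THF/MeOH, 0 °C) should reduce 10 to 3,5-bis(benzyloxy)-4-(hydroxymethyl)-2-(trimethylsilyl)phenyl trifluoromethanesulfonate F2. Appel bromination (CBr4, PPh3, CH2Cl2, 0 °C) should give 3,5-bis(benzyloxy)-4-(bromomethyl)-2-(trimethylsilyl)phenyl trifluoromethanesulfonate F3. This reactive 2,6-dialkoxybenzyl bromide should then C-alkylate the enolate of 2 (K2CO3, acetone, rt) at the carbon between its two carbonyl groups to give 12.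

Step 6. Butyllithium may attack silicon of the aryl silyl ether or the silyl shift may be incomplete, Tf2O may open the dioxolane, and the aryl–silicon bond may be protonated off during the acidic unmasking. The fallback masks the aldehyde only transiently and separates the triflation, so no acetal is made, met by Tf2O or hydrolysed. It sets out from 6 and comes back at 10. Adding 6 to lithium 4-methylpiperazin-1-ide (THF, −78 °C) should give the lithium [2,6-bis(benzyloxy)-3-bromo-4-(trimethylsilyloxy)phenyl](4-methylpiperazin-1-yl)methanolate F4 in the flask. n-BuLi then effects bromine–lithium exchange and the oxygen-to-carbon silyl shift, and aqueous NH4Cl returns the aldehyde as 2,6-bis(benzyloxy)-4-hydroxy-3-(trimethylsilyl)benzaldehyde F5. Triflation of F5 (Tf2O, pyridine, CH2Cl2, 0 °C) should give 10.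

Further compounds
F1 | step 9 | 1-(2,4,6-trihydroxyphenyl)butan-1-one | CCCC(=O)c1c(O)cc(O)cc1O
F2 | step 7 | 3,5-bis(benzyloxy)-4-(hydroxymethyl)-2-(trimethylsilyl)phenyl trifluoromethanesulfonate | C[Si](C)(C)c1c(OS(=O)(=O)C(F)(F)F)cc(OCc2ccccc2)c(CO)c1OCc1ccccc1
F3 | step 7 | 3,5-bis(benzyloxy)-4-(bromomethyl)-2-(trimethylsilyl)phenyl trifluoromethanesulfonate | C[Si](C)(C)c1c(OS(=O)(=O)C(F)(F)F)cc(OCc2ccccc2)c(CBr)c1OCc1ccccc1
F4 | step 6 | lithium [2,6-bis(benzyloxy)-3-bromo-4-(trimethylsilyloxy)phenyl](4-methylpiperazin-1-yl)methanolate (racemic, formed in the flask) | [Li+].[O-]C(N1CCN(C)CC1)c1c(OCc2ccccc2)c(Br)c(O[Si](C)(C)C)cc1OCc1ccccc1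
F5 | step 6 | 2,6-bis(benzyloxy)-4-hydroxy-3-(trimethylsilyl)benzaldehyde | O=Cc1c(OCc2ccccc2)c([Si](C)(C)C)c(O)cc1OCc1ccccc1
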